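The benzene ring of the chromene (C4a, C5, C6, C7, C8, C8a) is made, not bought. Oxygen on C8a and C7, hydrogen on C8 between them and the chiral chain on C6 is the pattern that a vinylketene and an alkoxyalkyne give on annulation. In step 11 an α-ethylidene acid chloride that already holds the (S)-centre, the (E)-alkene and the silylated acetylbenzofuranol is dehydrochlorinated and combined with methoxyacetylene. One operation forms C8a–C8, C7–C6 and C8a–C4a and delivers the 3-methoxy-4-alkylphenol. The acid chloride comes from an enantioselective diene hydroalkylation and a Doebner condensation; chromenylation and desilylation finish.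

Key step: step 11

Remarks on the chemistry:
- Atom labels C4a–C8a are those of the 2H-chromene ring of the target.
- The sense of induction in step 5 is assumed from the usual model for this ligand class; the antipodal ligand is used if a test run shows the (R)-adduct.
- Compounds 12, 20 and 25 each carry one extra stereocentre that is destroyed in the same step and is left undefined.
- Either alkene isomer of 13, 14 or 15 would give the same ketene 19.

Step 1
Reactants: 1 1-(2,4-dihydroxyphenyl)ethanone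
Product: 2 1-(2,4-dihydroxy-5-iodophenyl)ethanone
Conditions: ICl (1.05 equiv), AcOH, 20 °C
Reagents that add atoms: iodine monochloride, ClI
Why: Electrophilic aromatic iodination should go to C5, para to the chelated 2-OH and ortho to the free 4-OH, the less hindered of the two doubly activated positions, as in the usual 5-halogenation of this ketone.

Step 2
Reactants: 2 1-(2,4-dihydroxy-5-iodophenyl)ethanone, 3 (2E)-3-methylpent-2-en-4-yn-1-ol
Product: 5 1-[6-hydroxy-2-[(2E)-4-hydroxybut-2-en-2-yl]-1-benzofuran-5-yl]ethanone, via alkynylphenol 4 (not isolated)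
Conditions: PdCl2(PPh3)2 (3 mol %), CuI (6 mol %), Et3N, DMF, 60 °C
Reagents that add atoms: none
Why: Sonogashira coupling of the aryl iodide is followed in the same pot by metal-promoted 5-endo-dig attack of the neighbouring 4-OH on the alkyne (heteroannulation of ortho-alkynylphenols), which should give the 2-substituted benzofuran and leave the (E)-alkene, the allylic alcohol and the chelated OH untouched.

Step 3
Reactants: 5 1-[6-hydroxy-2-[(2E)-4-hydroxybut-2-en-2-yl]-1-benzofuran-5-yl]ethanone
Product: 6 (2E)-3-(5-acetyl-6-hydroxy-1-benzofuran-2-yl)but-2-enal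
Conditions: MnO2 (activated, excess), CH2Cl2, 20 °C
Reagents that add atoms: none
Why: MnO2 oxidises only the allylic primary alcohol (allylic alcohol oxidation) and should leave the hydrogen-bonded phenol and the alkene geometry alone.

Step 4
Reactants: 6 (2E)-3-(5-acetyl-6-hydroxy-1-benzofuran-2-yl)but-2-enal
Product: 7 1-[6-hydroxy-2-[(2E)-penta-2,4-dien-2-yl]-1-benzofuran-5-yl]ethanone
Conditions: Ph3PCH3Br (2.3 equiv), KOtBu (2.2 equiv), THF, 0 °C to 20 °C; aq. NH4Cl
Reagents that add atoms: methyltriphenylphosphonium bromide, C[P+](c1ccccc1)(c1ccccc1)c1ccccc1.[Br-]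
Why: Wittig methylenation should take the aldehyde in preference to the aryl methyl ketone, which is further deactivated as its ortho-phenoxide, so the second equivalent of ylide only deprotonates the phenol.

Step 5
Reactants: 7 1-[6-hydroxy-2-[(2E)-penta-2,4-dien-2-yl]-1-benzofuran-5-yl]ethanone, 8 2,2-dimethyl-1,3-dioxane-4,6-dione
Product: 9 5-[(2S,3E)-4-(5-acetyl-6-hydroxy-1-benzofuran-2-yl)pent-3-en-2-yl]-2,2-dimethyl-1,3-dioxane-4,6-dione
Conditions: [Pd(η3-C3H5)Cl]2 (2.5 mol %), (S)-tBu-PHOX (6 mol %), NaB[3,5-(CF3)2C6H3]4 (6 mol %), Et3N (1 equiv), 8 (2 equiv), CH2Cl2, 25 °C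
Reagents that add atoms: none
Why: Palladium hydride should add to the terminal vinyl group to give a π-allyl complex that the Meldrum's acid anion attacks at the less hindered CH(CH3) end (palladium-catalysed enantioselective 1,2-hydroalkylation of aryl dienes with strongly acidic C–H pronucleophiles), and the chiral P,N-ligand fixes which allyl face is attacked and so sets the new centre as S.

Step 6
Reactants: 9 5-[(2S,3E)-4-(5-acetyl-6-hydroxy-1-benzofuran-2-yl)pent-3-en-2-yl]-2,2-dimethyl-1,3-dioxane-4,6-dione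
Product: 10 2-[(2S,3E)-4-(5-acetyl-6-hydroxy-1-benzofuran-2-yl)pent-3-en-2-yl]propanedioic acid
Conditions: 0.1 M HCl, THF/H2O (2:1), 45 °C
Reagents that add atoms: water, O
Why: Acid-catalysed hydrolysis of the cyclic acylal should free the malonic acid and acetone below the temperature at which malonic acids lose CO2, and the stereocentre, which is not α to a carbonyl group, is not at risk.

Step 7
Reactants: 10 2-[(2S,3E)-4-(5-acetyl-6-hydroxy-1-benzofuran-2-yl)pent-3-en-2-yl]propanedioic acid, 11 acetaldehyde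
Product: 13 (2E)-2-[(2S,3E)-4-(5-acetyl-6-hydroxy-1-benzofuran-2-yl)pent-3-en-2-yl]but-2-enoic acid, via aldol adduct 12 (not isolated)
Conditions: 11 (6 equiv), piperidine (0.2 equiv), pyridine, 0 °C then 55 °C, sealed tube
Reagents that add atoms: none
Why: Knoevenagel–Doebner condensation of a monosubstituted malonic acid, in which amine-catalysed addition to acetaldehyde is followed by decarboxylative dehydration, should give the more stable (E)-2-alkylbut-2-enoic acid.

Step 8
Reactants: 13 (2E)-2-[(2S,3E)-4-(5-acetyl-6-hydroxy-1-benzofuran-2-yl)pent-3-en-2-yl]but-2-enoic acid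
Product: 14 tert-butyldimethylsilyl (2E)-2-[(2S,3E)-4-[5-acetyl-6-(tert-butyldimethylsilyloxy)-1-benzofuran-2-yl]pent-3-en-2-yl]but-2-enoate
Conditions: TBSCl (2.6 equiv), imidazole (5.5 equiv), DMF, 25 °C; non-aqueous work-up
Reagents that add atoms: tert-butyldimethylsilyl chloride, CC(C)(C)[Si](C)(C)Cl
Why: Silylation converts the phenol to its aryl silyl ether and the acid to its silyl ester in one operation, placed after the last aqueous acid or base so that the base-labile aryl silyl ether never meets hydroxide.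

Step 9
Reactants: 14 tert-butyldimethylsilyl (2E)-2-[(2S,3E)-4-[5-acetyl-6-(tert-butyldimethylsilyloxy)-1-benzofuran-2-yl]pent-3-en-2-yl]but-2-enoate
Product: 15 (2E)-2-[(2S,3E)-4-[5-acetyl-6-(tert-butyldimethylsilyloxy)-1-benzofuran-2-yl]pent-3-en-2-yl]but-2-enoyl chloride
Conditions: (COCl)2 (1.3 equiv), DMF (3 mol %), CH2Cl2, 0 °C to 20 °C; volatiles removed under high vacuum
Reagents that add atoms: oxalyl chloride, O=C(Cl)C(Cl)=O
Why: Silyl esters exchange directly with oxalyl chloride under DMF catalysis to give acid chlorides, so no HCl is formed that could add to the electron-rich alkene or cleave the aryl silyl ether.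

Step 10
Reactants: 16 2-chloro-1,1-dimethoxyethane
Product: 18 methoxyacetylene, via sodium methoxyacetylide 17 (not isolated)
Conditions: NaNH2 (3.1 equiv), liquid NH3, −33 °C; NH3 evaporated; sat. aq. NH4Cl, −20 °C; distilled into cold toluene
Reagents that add atoms: none
Why: Twofold base-induced elimination (HCl and MeOH) from the chloroacetal gives the sodium alkynyl ether, and protonation releases the volatile ynol ether, the standard preparation of alkoxyacetylenes.

Step 11
Reactants: 15 (2E)-2-[(2S,3E)-4-[5-acetyl-6-(tert-butyldimethylsilyloxy)-1-benzofuran-2-yl]pent-3-en-2-yl]but-2-enoyl chloride, 18 methoxyacetylene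
Product: 23 1-[6-(tert-butyldimethylsilyloxy)-2-[(2E,4S)-4-(4-hydroxy-2-methoxyphenyl)pent-2-en-2-yl]-1-benzofuran-5-yl]ethanone, via vinylketene 19 (not isolated), via vinylcyclobutenone 20 (not isolated), via dienylketene 21 (not isolated), via cyclohexadienone 22 (not isolated)
Conditions: 15 added over 4 h to 18 (8 equiv) and Et3N (1.4 equiv), toluene (0.03 M), 40 °C, sealed vessel; then 95 °C, 3 h
Reagents that add atoms: none
Why: Proposed new method: Et3N should remove HCl across the ethylidene methyl group and the acyl chloride of 15 to give vinylketene 19, whose carbonyl carbon is attacked by the nucleophilic CH of methoxyacetylene in a [2+2] cycloaddition to the 3-methoxy-4-vinylcyclobutenone 20; on heating, 4π electrocyclic opening gives dienylketene 21, which closes onto the vinyl CH2 to dienone 22 and tautomerises to phenol 23. The closest known chemistry is the Danheiser benzannulation, where the same vinylketene and alkoxyalkyne cascade starts from a cyclobutenone or an unsaturated α-diazo ketone, together with the known [2+2] trapping of vinylketenes made from unsaturated acid chlorides and amine; the new element is feeding a dehydrochlorination-derived vinylketene into the aromatic annulation. The benzene ring is closed by a thermal disrotatory 6π electrocyclisation that joins the ketene carbon (future C8a) to the terminal CH2 (future C4a), followed by enolisation, the four-membered ring serving only as a relay. No stereocentre is created: the ring-carbon epimers of 20 converge on opening, and the C–H of the existing (S)-centre sits on the α-carbon substituent and is not acidified by the acylammonium, ketene or dienone carbonyl, so it should pass through unchanged. The step needs regioselectivity (OH on C8a, H on C8, OMe on C7, chain on C6), which the polarity match between the ketene carbonyl carbon and the ynol ether CH secures, and chemoselectivity for alkyne capture over ketene dimerisation or acylation of the product phenol, which slow addition of 15 to a large excess of 18 at 40 °C before any heating secures; the unproductive rotamer of 21 simply recloses to 20 and re-enters.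

Step 12
Reactants: 23 1-[6-(tert-butyldimethylsilyloxy)-2-[(2E,4S)-4-(4-hydroxy-2-methoxyphenyl)pent-2-en-2-yl]-1-benzofuran-5-yl]ethanone, 24 3-methylbut-2-enal
Product: 27 1-[6-(tert-butyldimethylsilyloxy)-2-[(2E,4S)-4-(7-methoxy-2,2-dimethyl-2H-chromen-6-yl)pent-2-en-2-yl]-1-benzofuran-5-yl]ethanone, via benzodioxaborin 25 (not isolated), via quinone methide 26 (not isolated)
Conditions: PhB(OH)2 (1.1 equiv), 24 (1.5 equiv), AcOH (5 equiv), toluene, 110 °C, Dean–Stark
Reagents that add atoms: none
Why: Phenylboronic acid templates ortho-hydroxyalkylation of the phenol by the enal to a benzodioxaborin, whose thermal fragmentation gives an ortho-quinone methide that closes by oxa-6π electrocyclisation (boronic acid-mediated chromenylation); the ortho carbon not flanked by the methoxy group (future C4a) should react, and the silylated benzofuranol cannot compete.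

Step 13
Reactants: 27 1-[6-(tert-butyldimethylsilyloxy)-2-[(2E,4S)-4-(7-methoxy-2,2-dimethyl-2H-chromen-6-yl)pent-2-en-2-yl]-1-benzofuran-5-yl]ethanone
Product: 28 1-[6-hydroxy-2-[(2E,4S)-4-(7-methoxy-2,2-dimethyl-2H-chromen-6-yl)pent-2-en-2-yl]-1-benzofuran-5-yl]ethanone
Conditions: TBAF (1.1 equiv), AcOH (1.1 equiv), THF, 0 °C
Reagents that add atoms: none
Why: Fluoride cleaves the aryl silyl ether, which the ortho acetyl group activates, at 0 °C, and the acetic acid buffer keeps the liberated phenoxide from acting as a base on the chromene or the allylic centre.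

Compound list
1 | 1-(2,4-dihydroxyphenyl)ethanone (2,4-dihydroxyacetophenone) | CC(=O)c1ccc(O)cc1O | starting material
2 | 1-(2,4-dihydroxy-5-iodophenyl)ethanone | CC(=O)c1cc(I)c(O)cc1O | intermediate
3 | (2E)-3-methylpent-2-en-4-yn-1-ol | C#C/C(C)=C/CO | starting material
4 | 1-[2,4-dihydroxy-5-[(3E)-5-hydroxy-3-methylpent-3-en-1-yn-1-yl]phenyl]ethanone | CC(=O)c1cc(C#C/C(C)=C/CO)c(O)cc1O | intermediate
5 | 1-[6-hydroxy-2-[(2E)-4-hydroxybut-2-en-2-yl]-1-benzofuran-5-yl]ethanone | CC(=O)c1cc2cc(/C(C)=C/CO)oc2cc1O | intermediate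
6 | (2E)-3-(5-acetyl-6-hydroxy-1-benzofuran-2-yl)but-2-enal | CC(=O)c1cc2cc(/C(C)=C/C=O)oc2cc1O | intermediate
7 | 1-[6-hydroxy-2-[(2E)-penta-2,4-dien-2-yl]-1-benzofuran-5-yl]ethanone | CC(=O)c1cc2cc(/C(C)=C/C=C)oc2cc1O | intermediate
8 | 2,2-dimethyl-1,3-dioxane-4,6-dione (Meldrum's acid) | CC1(C)OC(=O)CC(=O)O1 | starting material
9 | 5-[(2S,3E)-4-(5-acetyl-6-hydroxy-1-benzofuran-2-yl)pent-3-en-2-yl]-2,2-dimethyl-1,3-dioxane-4,6-dione | CC1(C)OC(=O)C(C(=O)O1)[C@@H](C)/C=C(\C)c1cc2cc(C(C)=O)c(O)cc2o1 | intermediate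
10 | 2-[(2S,3E)-4-(5-acetyl-6-hydroxy-1-benzofuran-2-yl)pent-3-en-2-yl]propanedioic acid | OC(=O)C(C(=O)O)[C@@H](C)/C=C(\C)c1cc2cc(C(C)=O)c(O)cc2o1 | intermediate
11 | acetaldehyde | CC=O | starting material
12 | 2-(1-hydroxyethyl)-2-[(2S,3E)-4-(5-acetyl-6-hydroxy-1-benzofuran-2-yl)pent-3-en-2-yl]propanedioic acid (carbinol epimers) | CC(O)C(C(=O)O)(C(=O)O)[C@@H](C)/C=C(\C)c1cc2cc(C(C)=O)c(O)cc2o1 | intermediate
13 | (2E)-2-[(2S,3E)-4-(5-acetyl-6-hydroxy-1-benzofuran-2-yl)pent-3-en-2-yl]but-2-enoic acid | C/C=C(/C(=O)O)[C@@H](C)/C=C(\C)c1cc2cc(C(C)=O)c(O)cc2o1 | intermediate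
14 | tert-butyldimethylsilyl (2E)-2-[(2S,3E)-4-[5-acetyl-6-(tert-butyldimethylsilyloxy)-1-benzofuran-2-yl]pent-3-en-2-yl]but-2-enoate | C/C=C(/C(=O)O[Si](C)(C)C(C)(C)C)[C@@H](C)/C=C(\C)c1cc2cc(C(C)=O)c(O[Si](C)(C)C(C)(C)C)cc2o1 | intermediate
15 | (2E)-2-[(2S,3E)-4-[5-acetyl-6-(tert-butyldimethylsilyloxy)-1-benzofuran-2-yl]pent-3-en-2-yl]but-2-enoyl chloride | C/C=C(/C(Cl)=O)[C@@H](C)/C=C(\C)c1cc2cc(C(C)=O)c(O[Si](C)(C)C(C)(C)C)cc2o1 | intermediate
16 | 2-chloro-1,1-dimethoxyethane (chloroacetaldehyde dimethyl acetal) | COC(CCl)OC | starting material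
17 | sodium methoxyacetylide | [Na+].[C-]#COC | intermediate
18 | methoxyacetylene | COC#C | intermediate
19 | 2-[(2S,3E)-4-[5-acetyl-6-(tert-butyldimethylsilyloxy)-1-benzofuran-2-yl]pent-3-en-2-yl]buta-1,3-dien-1-one | C=CC(=C=O)[C@@H](C)/C=C(\C)c1cc2cc(C(C)=O)c(O[Si](C)(C)C(C)(C)C)cc2o1 | intermediate
20 | 4-ethenyl-3-methoxy-4-[(2S,3E)-4-[5-acetyl-6-(tert-butyldimethylsilyloxy)-1-benzofuran-2-yl]pent-3-en-2-yl]cyclobut-2-en-1-one (both C4 epimers) | COC1=CC(=O)C1(C=C)[C@@H](C)/C=C(\C)c1cc2cc(C(C)=O)c(O[Si](C)(C)C(C)(C)C)cc2o1 | intermediate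
21 | (3Z)-3-methoxy-4-[(2S,3E)-4-[5-acetyl-6-(tert-butyldimethylsilyloxy)-1-benzofuran-2-yl]pent-3-en-2-yl]hexa-1,3,5-trien-1-one | C=C/C(=C(\C=C=O)OC)[C@@H](C)/C=C(\C)c1cc2cc(C(C)=O)c(O[Si](C)(C)C(C)(C)C)cc2o1 | intermediate
22 | 3-methoxy-4-[(2S,3E)-4-[5-acetyl-6-(tert-butyldimethylsilyloxy)-1-benzofuran-2-yl]pent-3-en-2-yl]cyclohexa-2,4-dien-1-one | COC1=CC(=O)CC=C1[C@@H](C)/C=C(\C)c1cc2cc(C(C)=O)c(O[Si](C)(C)C(C)(C)C)cc2o1 | intermediate
23 | 1-[6-(tert-butyldimethylsilyloxy)-2-[(2E,4S)-4-(4-hydroxy-2-methoxyphenyl)pent-2-en-2-yl]-1-benzofuran-5-yl]ethanone | COc1cc(O)ccc1[C@@H](C)/C=C(\C)c1cc2cc(C(C)=O)c(O[Si](C)(C)C(C)(C)C)cc2o1 | intermediate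
24 | 3-methylbut-2-enal | CC(C)=CC=O | starting material
25 | 1-[6-(tert-butyldimethylsilyloxy)-2-[(2E,4S)-4-[7-methoxy-4-(2-methylprop-1-enyl)-2-phenyl-4H-1,3,2-benzodioxaborinin-6-yl]pent-2-en-2-yl]-1-benzofuran-5-yl]ethanone (C4 epimers) | COc1cc2OB(c3ccccc3)OC(C=C(C)C)c2cc1[C@@H](C)/C=C(\C)c1cc3cc(C(C)=O)c(O[Si](C)(C)C(C)(C)C)cc3o1 | intermediate
26 | 3-methoxy-6-(3-methylbut-2-enylidene)-4-[(2S,3E)-4-[5-acetyl-6-(tert-butyldimethylsilyloxy)-1-benzofuran-2-yl]pent-3-en-2-yl]cyclohexa-2,4-dien-1-one | COC1=CC(=O)C(=CC=C(C)C)C=C1[C@@H](C)/C=C(\C)c1cc2cc(C(C)=O)c(O[Si](C)(C)C(C)(C)C)cc2o1 | intermediate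
27 | 1-[6-(tert-butyldimethylsilyloxy)-2-[(2E,4S)-4-(7-methoxy-2,2-dimethyl-2H-chromen-6-yl)pent-2-en-2-yl]-1-benzofuran-5-yl]ethanone | COc1cc2c(cc1[C@@H](C)/C=C(\C)c1cc3cc(C(C)=O)c(O[Si](C)(C)C(C)(C)C)cc3o1)C=CC(C)(C)O2 | intermediate
28 | 1-[6-hydroxy-2-[(2E,4S)-4-(7-methoxy-2,2-dimethyl-2H-chromen-6-yl)pent-2-en-2-yl]-1-benzofuran-5-yl]ethanone | COc1cc2c(cc1[C@@H](C)/C=C(\C)c1cc3cc(C(C)=O)c(O)cc3o1)C=CC(C)(C)O2 | target

Total steps: 13. Longest linear sequence: 12 (steps 1 to 9 and 11 to 13); step 10 is a one-step branch.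

Steps most likely to fail

Step 11 (Proposed new method). What may go wrong: dimerisation or oligomerisation of the vinylketene outrunning its capture by the alkyne, acylation of the newly formed phenol by ketene still present, or stalling at the cyclobutenone stage. Fallback, known chemistry, sets out from 7 and comes back at 27; the aromatic ring is brought in preformed instead of being built. Diene 7 is silylated (TBSCl, imidazole, DMF) to 1-[6-(tert-butyldimethylsilyloxy)-2-[(2E)-penta-2,4-dien-2-yl]-1-benzofuran-5-yl]ethanone F1. Commercial 4-bromo-3-methoxyphenol is chromenylated with 24 (PhB(OH)2, AcOH, toluene, reflux) to 6-bromo-7-methoxy-2,2-dimethyl-2H-chromene F2. Bromine–lithium exchange (n-BuLi, THF, −78 °C), B(OiPr)3 and dilute HCl turn it into (7-methoxy-2,2-dimethyl-2H-chromen-6-yl)boronic acid F3. Nickel-catalysed enantioselective 1,2-hydroarylation of F1 with F3 (Ni(cod)2, chiral spiro aminophosphine ligand, MeOH/toluene), a known reaction of 1-aryl-1,3-dienes with arylboronic acids, should give 27, and step 13 follows.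

Step 5. What may go wrong: slow hydropalladation of the 1,1-disubstituted diene, or poor facial control at the π-allyl stage. Fallback sets out from 6 and comes back at 10; the centre is set on oxygen first and then transferred. Catalytic asymmetric methylation of enal 6 (Me2Zn, (−)-MIB, toluene, 0 °C) should give 1-[6-hydroxy-2-[(2E,4S)-4-hydroxypent-2-en-2-yl]-1-benzofuran-5-yl]ethanone F4. ClCO2Me, pyridine and DMAP give methyl [(2S,3E)-4-[5-acetyl-6-(methoxycarbonyloxy)-1-benzofuran-2-yl]pent-3-en-2-yl] carbonate F5. Tsuji–Trost alkylation with dimethyl malonate (Pd(PPh3)4, THF; net retention by double inversion, attack at the less substituted allyl terminus) gives dimethyl 2-[(2S,3E)-4-[5-acetyl-6-(methoxycarbonyloxy)-1-benzofuran-2-yl]pent-3-en-2-yl]propanedioate F6. KOH in aqueous MeOH, then acidification, removes both esters and the aryl carbonate and returns the route to 10.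

Step 7. What may go wrong: sluggish addition of the hindered malonic acid, plain decarboxylation without condensation, or amine-mediated condensation of acetaldehyde at the ortho-hydroxyacetyl group. Fallback sets out from 6 and comes back at 13; the condensation is replaced by an olefination. Enal 6 is taken to the bis-carbonate F5 as in the fallback for step 5. Tsuji–Trost alkylation of triethyl phosphonoacetate (Pd(PPh3)4, THF) gives ethyl (3S,4E)-5-[5-acetyl-6-(methoxycarbonyloxy)-1-benzofuran-2-yl]-2-(diethoxyphosphoryl)-3-methylhex-4-enoate F7. Horner–Wadsworth–Emmons reaction with 11 (NaH, THF, 0 °C) gives ethyl (2E)-2-[(2S,3E)-4-[5-acetyl-6-(methoxycarbonyloxy)-1-benzofuran-2-yl]pent-3-en-2-yl]but-2-enoate F8; either alkene isomer serves, since both lead to the same ketene. LiOH in aqueous THF/MeOH, then acidification, cleaves the ester and the carbonate to 13.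

Further compounds
F1 | step 11 | 1-[6-(tert-butyldimethylsilyloxy)-2-[(2E)-penta-2,4-dien-2-yl]-1-benzofuran-5-yl]ethanone | CC(=O)c1cc2cc(/C(C)=C/C=C)oc2cc1O[Si](C)(C)C(C)(C)C
F2 | step 11 | 6-bromo-7-methoxy-2,2-dimethyl-2H-chromene | COc1cc2OC(C)(C)C=Cc2cc1Br
F3 | step 11 | (7-methoxy-2,2-dimethyl-2H-chromen-6-yl)boronic acid | COc1cc2OC(C)(C)C=Cc2cc1B(O)O
F4 | step 5 | 1-[6-hydroxy-2-[(2E,4S)-4-hydroxypent-2-en-2-yl]-1-benzofuran-5-yl]ethanone | O[C@@H](C)/C=C(\C)c1cc2cc(C(C)=O)c(O)cc2o1
F5 | step 5 | methyl [(2S,3E)-4-[5-acetyl-6-(methoxycarbonyloxy)-1-benzofuran-2-yl]pent-3-en-2-yl] carbonate | COC(=O)O[C@@H](C)/C=C(\C)c1cc2cc(C(C)=O)c(OC(=O)OC)cc2o1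
F6 | step 5 | dimethyl 2-[(2S,3E)-4-[5-acetyl-6-(methoxycarbonyloxy)-1-benzofuran-2-yl]pent-3-en-2-yl]propanedioate | COC(=O)C(C(=O)OC)[C@@H](C)/C=C(\C)c1cc2cc(C(C)=O)c(OC(=O)OC)cc2o1
F7 | step 7 | ethyl (3S,4E)-5-[5-acetyl-6-(methoxycarbonyloxy)-1-benzofuran-2-yl]-2-(diethoxyphosphoryl)-3-methylhex-4-enoate | CCOC(=O)C(P(=O)(OCC)OCC)[C@@H](C)/C=C(\C)c1cc2cc(C(C)=O)c(OC(=O)OC)cc2o1
F8 | step 7 | ethyl (2E)-2-[(2S,3E)-4-[5-acetyl-6-(methoxycarbonyloxy)-1-benzofuran-2-yl]pent-3-en-2-yl]but-2-enoate | C/C=C(/C(=O)OCC)[C@@H](C)/C=C(\C)c1cc2cc(C(C)=O)c(OC(=O)OC)cc2o1
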